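## The problem

Target 31 is a trans-3,4-dibenzylbutyrolactone in which each benzyl group is itself a β-5-linked phenylpropanoid pair. The C4 benzyl carbon sits on C5 of a 2-aryl-3-(hydroxymethyl)-7-methoxy-2,3-dihydrobenzofuran (benzo ring C, ring D at C2). The C3 benzyl carbon sits on ring B of a 1,2-diarylpropane-1,3-diol (ring A on the carbinol carbon C7'', ring B on C8'', CH2OH as C9''), which is the same pair with the oxygen ring left open. The skeleton is therefore three blocks joined through two CH2 groups, and it is best assembled convergently at the lactone. The six stereocentres fall into three pairs: lactone C3/C4 (3R,4R, trans), dihydrobenzofuran C2/C3 (2S,3R, trans) and C7''/C8'' (S,S, hydroxyl and ring B anti along the chain). Inside a pair one centre can steer the other (C4 the alkylation at C3, C2 the ring closure at C3, one aldol both C7'' and C8''), but CH2–arene spacers insulate the pairs, so each pair needs its own source of absolute configuration. The fragile sites are the benzylic C7''–OH (para to the oxygen of ring A and beside the ortho-phenol of ring B, so acid would epimerise it or close a second dihydrobenzofuran), the benzylic C2–O1 bond of the same kind, the lactone and three free phenols; the last steps must therefore be neutral. The feature that makes the key step possible is that C3 of the dihydrobenzofuran is bonded to the ring C carbon C3a, ortho to O1, and carries a CH2–O group: this is the array left when an aryl radical at C3a closes onto the vinyl group of an O-(1-arylallyl) ether and the new primary radical is oxygenated. Rings B and C share the substitution pattern of a 5-substituted vanillyl unit, and rings A and D are plain guaiacyl rings, so two kinds of vanillin-type building block serve both halves.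

## Retrosynthesis

**End game (31 ⇐ 30 ⇐ 29).** No skeletal bond is cut. The three phenols are carried as benzyl ethers and the three alcohols as tert-butyldimethylsilyl ethers in 29. Fluoride removes the silyl groups (30) and neutral hydrogenolysis comes last, so that neither acid nor base meets the free C7''–OH/ortho-phenol pair.

**Lactone C3–CH2 bond (29 ⇒ 15 + 28).** This cut divides the target into two halves of similar size, lactone 15 (rings C/D) and benzylic bromide 28 (rings A/B). Cutting the C4–CH2 bond instead would call for a conjugate addition to a butenolide with weaker stereocontrol. The forward reaction is alkylation of the lithium enolate of a β-substituted butyrolactone anti to the C4 substituent, the standard entry to trans-dibenzyl lactones. It asks only for a primary benzylic bromide that tolerates no acid.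

**Lactone ring (15 ⇐ 14 ⇐ 13 ⇐ 11 ⇐ 10 ⇒ 8 + 9).** The four lactone carbons come in one piece from dimethyl succinate 9 by Stobbe condensation with aldehyde 8. The ring C CH2–C4 bond is first made as a C=C bond (10), and C4 is then set by asymmetric hydrogenation (11). Reduction of the ester and lactonisation (through 12) give 13. Going through the benzylic bromide of 8 and an auxiliary-controlled succinate alkylation would cost two more steps. The aminoxyl ether is kept as a protecting group through these steps; zinc cleaves its N–O bond only at 13, when no aldehyde is left, and 14 is silylated to 15.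

**Key disconnection (8 ⇒ 6 + 7).** The C3a–C3 bond and the exocyclic CH2–O bond are cut together. Aldehyde 8 then comes from the aryl iodide ether 6 and TEMPO 7 by 5-exo aryl radical cyclisation and aminoxyl capture. Compared with cutting O1–C2 or C2–C3 (see below), this cut removes in one step the ring, a C–C bond, a stereocentre and the oxygen at the correct oxidation level. It leaves a precursor with a single stereocentre and the formyl handle already in place. It asks for 5-exo over 6-endo closure, closure before the aryl radical is intercepted, and trans induction from C2.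

**Allylic ether (6 ⇒ 4 + 5).** The C2–O(aryl) bond is cut to the achiral linear carbonate 4 and 5-iodovanillin 5. Displacement at a preformed secondary 1-arylallyl centre would run through ionisation and allylic transposition. A branch-selective iridium-catalysed allylic substitution creates the centre by catalyst control instead. It has to work with a hindered, weakly nucleophilic aryloxide.

**Carbonate (4 ⇐ 3 ⇐ 2 ⇐ 1).** Functional-group changes only, from ferulic acid 1: double benzylation, reduction of the ester, acylation.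

**Western bromide (28 ⇐ 27 ⇐ 26 ⇐ 25).** The benzylic bromide is traced to a methyl ester on ring B, which survives all earlier steps and is reduced only after the diol is silylated. No protecting group is then needed for the benzylic carbon.

**C7''–C8'' bond (25 ⇐ 23 ⇒ 21 + 22).** An aldol between the arylacetyl imide 21 and 4-(benzyloxy)-3-methoxybenzaldehyde 22 sets both centres at once; reduction (through 24) gives diol 25. The anti relation excludes the boron syn-aldol. Hydride reduction of the corresponding ketone would give the syn isomer, and aryl addition to an α-aryl aldehyde would need a configurationally labile substrate. The forward reaction is therefore the magnesium-catalysed anti-aldol of the oxazolidinone imide with a non-enolisable aldehyde.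

**Ring B–CH2 bond (21 ⇐ 19 ⇐ 18 ⇒ 17 ⇐ 16).** The acetic acid side chain is attached to the aryl bromide 17 (from methyl 5-bromovanillate 16) by palladium-catalysed coupling with a Reformatsky reagent. Acidolysis gives acid 19, and acylation of the auxiliary (through 20) gives 21.

## Roads not taken

**Alternative 1:** The cut is O1–C2. Ag2O would oxidise the 4-hydroxy-3-methoxybenzyl group of the diarylpropane A2 to the quinone methide A3, fluoride would free the ring C phenoxide, and conjugate addition to the methide carbon would close the ring to A1.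
- Merits: the closure is anchored on a C3 centre set earlier, it is reversible through A3, so the trans isomer is reached under thermodynamic control and corrects itself. It uses no tin and no enantioselective etherification.
- Weak points: A3 carries the C3 hydrogen next to the methide, and tautomerisation toward the conjugated alkene would erase the very centre that controls the step. Oxidation of a simple 4-alkylguaiacol by Ag2O is slow. Ring D must be a free phenol for the step and be protected again afterwards. The bromide of A1 still has to be turned into a carbon handle for the lactone, and A2 itself needs a multi-step asymmetric synthesis.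
- Comparison: in diastereocontrol this road is better than the chosen plan, which relies on a kinetic preference and must discard the cis isomer. The chosen plan sets against this a closure that forms the C–C bond, the ring and the C–O bond in one step, and a shorter path to the aldehyde-bearing ring C.

**Alternative 2:** The cut is C2–C3. A chiral dirhodium tetracarboxylate such as Rh2(R-PTTL)4 would decompose the aryldiazoacetate A5, and the carbene carbon would insert into the benzylic C–H of the ortho aryloxymethyl ether to give the cis ester A4.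
- Merits: the step is catalytic and enantioselective, the cis selectivity of such insertions is high, and the ester makes C3 epimerisable, so trans is reached reliably with C2 as anchor. A5 comes from a simple benzyl ether by diazo transfer.
- Weak points: after ring closure, C3 of A4 must be epimerised, the ester reduced and the alcohol protected before the oxidation level of 8 is reached. Alkoxide epimerisation of a β-aryloxy ester risks ring opening by elimination, which would erase C2. The bromide again needs conversion to a formyl group, and a diazo compound has to be handled on scale.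
- Comparison: in enantio- and diastereocontrol this road is at least as good as the chosen plan and is arguably better secured for 2-aryl-dihydrobenzofurans. The chosen plan sets against it three to four fewer steps to the stage of 8 and no diazo chemistry, at the price of a less secure etherification with a hindered phenol.

**Alternative 3:** The cut is the O–C5 bond of the lactone. A chiral Brønsted acid and hydrogen peroxide would insert oxygen into one of the two diastereotopic acyl–CH2 bonds of cyclobutanone A7 to give lactone A6, which is identical with 15.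
- Merits: the stereo-defining step is metal-free and creates C4 late from a prochiral ring.
- Weak points: A7 has to be built from an allyl group on ring C by ketene cycloaddition and dechlorination, several steps beyond aldehyde 8, where the Stobbe route needs one. Desymmetrising oxidations of 3-benzylcyclobutanones are generally less selective than hydrogenation of benzylidenesuccinates. Because the substrate is already chiral, the minor isomer would be a diastereomer with remote centres that is hard to remove. Peroxide and acid also meet the ionisable C2–O1 bond. This road says nothing about the dihydrobenzofuran, which still needs one of the other closures.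
- Comparison: for the single stereo-defining event it is comparable and avoids a precious-metal catalyst. The chosen plan reaches the same lactone in fewer steps and with better-precedented selectivity.

Key step: step 5

Assumption: the sense of induction of the three catalyst- or auxiliary-controlled steps (4, 7, 15) is assigned by analogy with cinnamyl carbonates, β-aryl itaconate half-esters and N-propionyl oxazolidinones; if one proved opposite, the antipodal ligand or auxiliary would be used with no other change.

## Steps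

**Step 1**
Reactants: 1 ferulic acid
Product: 2 benzyl (E)-3-[4-(benzyloxy)-3-methoxyphenyl]prop-2-enoate
Conditions: BnBr (2.3 equiv), K2CO3, DMF, 60 °C
Reagents that add atoms: benzyl bromide, BrCc1ccccc1
Why: Williamson alkylation of the phenoxide and of the carboxylate in one operation; the alkene geometry is untouched.

**Step 2**
Reactants: 2 benzyl (E)-3-[4-(benzyloxy)-3-methoxyphenyl]prop-2-enoate
Product: 3 (E)-3-[4-(benzyloxy)-3-methoxyphenyl]prop-2-en-1-ol
Conditions: i-Bu2AlH (3 equiv), CH2Cl2, −78 → 0 °C
Reagents that add atoms: none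
Why: 1,2-reduction of an α,β-unsaturated ester by i-Bu2AlH gives the allylic alcohol without touching the alkene or the aryl benzyl ether.

**Step 3**
Reactants: 3 (E)-3-[4-(benzyloxy)-3-methoxyphenyl]prop-2-en-1-ol
Product: 4 (E)-3-[4-(benzyloxy)-3-methoxyphenyl]prop-2-en-1-yl methyl carbonate
Conditions: ClCO2Me, pyridine, CH2Cl2, 0 °C
Reagents that add atoms: methyl chloroformate, COC(=O)Cl
Why: Acylation of a primary allylic alcohol; the electron-rich carbonate is kept cold and used without acidic contact.

**Step 4**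
Reactants: 4 (E)-3-[4-(benzyloxy)-3-methoxyphenyl]prop-2-en-1-yl methyl carbonate; 5 5-iodovanillin
Product: 6 4-{[(1S)-1-[4-(benzyloxy)-3-methoxyphenyl]prop-2-en-1-yl]oxy}-3-iodo-5-methoxybenzaldehyde
Conditions: 5, LiN(SiMe3)2, THF, 0 °C; then 4, [Ir(cod)Cl]2 (2 mol%), (Sa,Sc,Sc)-O,O'-(1,1'-binaphthyl-2,2'-diyl)-N,N-bis(1-phenylethyl)phosphoramidite (4 mol%), 25–40 °C
Reagents that add atoms: none
Why: Iridium-catalysed asymmetric allylic etherification: the cyclometalated iridium phosphoramidite complex ionises the linear carbonate and the lithium aryloxide attacks the aryl-bearing allyl terminus, giving the branched ether with the catalyst setting the new centre as S. The aryloxide is a weak base, which limits re-ionisation of the product, and the product is purified on base-washed silica.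

**Step 5**
Reactants: 6 4-{[(1S)-1-[4-(benzyloxy)-3-methoxyphenyl]prop-2-en-1-yl]oxy}-3-iodo-5-methoxybenzaldehyde; 7 TEMPO
Product: 8 (2S,3R)-2-[4-(benzyloxy)-3-methoxyphenyl]-7-methoxy-3-{[(2,2,6,6-tetramethylpiperidin-1-yl)oxy]methyl}-2,3-dihydro-1-benzofuran-5-carbaldehyde
Conditions: 7 (5 equiv), Bu3SnH (3 equiv, slow addition), benzene, 70 °C
Reagents that add atoms: none
Why: Tributylstannyl radicals, formed when the aminoxyl abstracts hydrogen from Bu3SnH, abstract iodine from 6, and the aryl radical at C3a adds to the internal vinyl carbon, forming C3a–C3 and the five-membered oxygen ring in a 5-exo-trig closure. The resulting primary radical is captured by 7 at close to the diffusion limit, forming the CH2–O bond before it can rearrange or fragment. The closest known reaction type is the tin hydride/TEMPO aryl radical–alkene cyclisation with aminoxyl trapping used for 3-(oxymethyl)indolines and -dihydrobenzofurans. The new centre C3 is controlled by C2: in the chair-like transition state the C2 aryl group lies pseudo-equatorial, which places the CH2 radical trans to it and gives (2S,3R). The step needs 5-exo over 6-endo closure, which the geometry of the ortho-allyloxyaryl radical secures, and closure before capture or reduction of the aryl radical, which the very high rate of this cyclisation and the low stationary stannane concentration secure. It also needs trans over cis selectivity, which rests on the size of the C2 aryl group; the minor cis isomer is to be removed by chromatography. The aldehyde, the benzyl ether and the ionisable C2–O1 bond are not affected under these neutral conditions.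

**Step 6**
Reactants: 8 (2S,3R)-2-[4-(benzyloxy)-3-methoxyphenyl]-7-methoxy-3-{[(2,2,6,6-tetramethylpiperidin-1-yl)oxy]methyl}-2,3-dihydro-1-benzofuran-5-carbaldehyde; 9 dimethyl succinate
Product: 10 (E)-3-(methoxycarbonyl)-4-[the dihydrobenzofuran-5-yl group of 8]but-3-enoic acid
Conditions: 9 (3 equiv), NaOMe, MeOH, reflux; then aq. HCl
Reagents that add atoms: none
Why: Stobbe condensation: aldol addition of the succinate enolate, lactonisation and base-induced ring opening give the arylidene half-ester, with the acid on the CH2 arm. The aldehyde is non-enolisable and the alkoxyamine and benzyl ether are stable to methoxide.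

**Step 7**
Reactants: 10 (E)-3-(methoxycarbonyl)-4-[the dihydrobenzofuran-5-yl group of 8]but-3-enoic acid
Product: 11 (3R)-3-(methoxycarbonyl)-4-[the dihydrobenzofuran-5-yl group of 8]butanoic acid
Conditions: H2 (5 atm), [Rh(cod)((S,S)-Et-DuPhos)]OTf (1 mol%), NaOMe (10 mol%), MeOH, 25 °C
Reagents that add atoms: none
Why: Rhodium-catalysed asymmetric hydrogenation of a Stobbe half-ester (β-aryl itaconate type): carboxylate and alkene bind the metal and the ligand fixes the face, setting the future lactone C4 as R under catalyst control. The aryl benzyl ether and the N–O bond are inert to this homogeneous catalyst.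

**Step 8**
Reactants: 11 (3R)-3-(methoxycarbonyl)-4-[the dihydrobenzofuran-5-yl group of 8]butanoic acid
Product: 13 (4R)-4-{[(2S,3R)-2-[4-(benzyloxy)-3-methoxyphenyl]-7-methoxy-3-{[(2,2,6,6-tetramethylpiperidin-1-yl)oxy]methyl}-2,3-dihydro-1-benzofuran-5-yl]methyl}oxolan-2-one, via hydroxy acid 12 (not isolated)
Conditions: KOH (1 equiv), EtOH; CaCl2, NaBH4, −10 °C → rt; then 1 M HCl, rt
Reagents that add atoms: none
Why: Calcium borohydride reduces the methyl ester while the carboxylate salt is inert, and mild acidification closes the γ-hydroxy acid to the β-substituted butyrolactone; C4 is not touched.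

**Step 9**
Reactants: 13 (4R)-4-{[(2S,3R)-2-[4-(benzyloxy)-3-methoxyphenyl]-7-methoxy-3-{[(2,2,6,6-tetramethylpiperidin-1-yl)oxy]methyl}-2,3-dihydro-1-benzofuran-5-yl]methyl}oxolan-2-one
Product: 14 (4R)-4-{[(2S,3R)-2-[4-(benzyloxy)-3-methoxyphenyl]-3-(hydroxymethyl)-7-methoxy-2,3-dihydro-1-benzofuran-5-yl]methyl}oxolan-2-one
Conditions: Zn dust, AcOH/THF/H2O (3:1:1), 60 °C
Reagents that add atoms: none
Why: Reductive cleavage of the alkoxyamine N–O bond by zinc in acetic acid frees the primary alcohol. Lactone and benzyl ether are stable, and no aldehyde remains to be reduced.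

**Step 10**
Reactants: 14 (4R)-4-{[(2S,3R)-2-[4-(benzyloxy)-3-methoxyphenyl]-3-(hydroxymethyl)-7-methoxy-2,3-dihydro-1-benzofuran-5-yl]methyl}oxolan-2-one
Product: 15 (4R)-4-{[(2S,3R)-2-[4-(benzyloxy)-3-methoxyphenyl]-3-{[(tert-butyldimethylsilyl)oxy]methyl}-7-methoxy-2,3-dihydro-1-benzofuran-5-yl]methyl}oxolan-2-one
Conditions: t-BuMe2SiCl, imidazole, DMF, rt
Reagents that add atoms: tert-butyldimethylsilyl chloride, CC(C)(C)[Si](C)(C)Cl
Why: Silylation of a primary alcohol under non-enolising conditions, so that the alkoxide cannot compete in the later enolate alkylation.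

**Step 11**
Reactants: 16 methyl 3-bromo-4-hydroxy-5-methoxybenzoate
Product: 17 methyl 4-(benzyloxy)-3-bromo-5-methoxybenzoate
Conditions: BnBr, K2CO3, DMF, 60 °C
Reagents that add atoms: benzyl bromide, BrCc1ccccc1
Why: Williamson benzylation of a hindered but acidic phenol.

**Step 12**
Reactants: 17 methyl 4-(benzyloxy)-3-bromo-5-methoxybenzoate
Product: 18 methyl 4-(benzyloxy)-3-(2-tert-butoxy-2-oxoethyl)-5-methoxybenzoate
Conditions: BrZnCH2CO2t-Bu (1.3 equiv), Pd(dba)2 (2 mol%), P(t-Bu)3 (2 mol%), THF, rt → 50 °C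
Reagents that add atoms: (2-tert-butoxy-2-oxoethyl)zinc bromide, CC(C)(C)OC(=O)C[Zn]Br
Why: Negishi-type palladium-catalysed coupling of an aryl bromide with a Reformatsky reagent (α-arylation of an ester zinc enolate). The zinc enolate tolerates the methyl ester, and the bulky electron-rich phosphine allows oxidative addition beside the ortho benzyloxy group.

**Step 13**
Reactants: 18 methyl 4-(benzyloxy)-3-(2-tert-butoxy-2-oxoethyl)-5-methoxybenzoate
Product: 19 [2-(benzyloxy)-3-methoxy-5-(methoxycarbonyl)phenyl]acetic acid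
Conditions: CF3CO2H/CH2Cl2 (1:3), 0 °C → rt
Reagents that add atoms: none
Why: Acidolysis of the tert-butyl ester with loss of isobutene; the methyl ester and the aryl benzyl ether are stable to brief exposure.

**Step 14**
Reactants: 19 [2-(benzyloxy)-3-methoxy-5-(methoxycarbonyl)phenyl]acetic acid
Product: 21 methyl 4-(benzyloxy)-3-{2-[(4S)-4-benzyl-2-oxo-1,3-oxazolidin-3-yl]-2-oxoethyl}-5-methoxybenzoate, via mixed pivalic anhydride 20 (not isolated)
Conditions: t-BuCOCl, Et3N, THF, −20 °C; then (S)-4-benzyl-1,3-oxazolidin-2-one, LiCl, −20 °C → rt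
Reagents that add atoms: (S)-4-benzyl-1,3-oxazolidin-2-one, O=C1N[C@@H](Cc2ccccc2)CO1; pivaloyl chloride (atoms in intermediate 20 only), CC(C)(C)C(=O)Cl
Why: N-acylation of the oxazolidinone through the mixed anhydride; the hindered pivaloyl carbonyl directs attack to the arylacetyl carbonyl.

**Step 15**
Reactants: 21 methyl 4-(benzyloxy)-3-{2-[(4S)-4-benzyl-2-oxo-1,3-oxazolidin-3-yl]-2-oxoethyl}-5-methoxybenzoate; 22 4-(benzyloxy)-3-methoxybenzaldehyde
Product: 23 methyl 4-(benzyloxy)-3-{(2R,3S)-1-[(4S)-4-benzyl-2-oxo-1,3-oxazolidin-3-yl]-3-[4-(benzyloxy)-3-methoxyphenyl]-1-oxo-3-[(trimethylsilyl)oxy]propan-2-yl}-5-methoxybenzoate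
Conditions: 22 (1.2 equiv), MgCl2 (20 mol%), Et3N, Me3SiCl, EtOAc, rt
Reagents that add atoms: chlorotrimethylsilane, C[Si](C)(C)Cl
Why: Magnesium-catalysed direct anti-aldol of an N-acyl oxazolidinone with a non-enolisable aromatic aldehyde. Soft enolisation gives the chelated (Z)-enolate, the aldehyde adds to the face away from the 4-benzyl group, and silylation of the aldolate makes the addition irreversible and turns the catalyst over. This sets C8'' and C7'' together with the anti relation; C8'' is R here and becomes S on reduction only through the change of substituent priorities.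

**Step 16**
Reactants: 23 methyl 4-(benzyloxy)-3-{(2R,3S)-1-[(4S)-4-benzyl-2-oxo-1,3-oxazolidin-3-yl]-3-[4-(benzyloxy)-3-methoxyphenyl]-1-oxo-3-[(trimethylsilyl)oxy]propan-2-yl}-5-methoxybenzoate
Product: 25 methyl 4-(benzyloxy)-3-{(1S,2S)-1-[4-(benzyloxy)-3-methoxyphenyl]-1,3-dihydroxypropan-2-yl}-5-methoxybenzoate, via trimethylsilyl ether alcohol 24 (not isolated)
Conditions: LiBH4, MeOH (1.1 equiv), THF, 0 °C; then K2CO3, MeOH, rt
Reagents that add atoms: none
Why: LiBH4 reduces the activated imide carbonyl much faster than the electron-rich methyl benzoate and releases the auxiliary. The silylated oxygen cannot trigger retro-aldol cleavage, and carbonate in methanol then removes the labile trimethylsilyl group.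

**Step 17**
Reactants: 25 methyl 4-(benzyloxy)-3-{(1S,2S)-1-[4-(benzyloxy)-3-methoxyphenyl]-1,3-dihydroxypropan-2-yl}-5-methoxybenzoate
Product: 26 methyl 4-(benzyloxy)-3-{(1S,2S)-1-[4-(benzyloxy)-3-methoxyphenyl]-1,3-bis[(tert-butyldimethylsilyl)oxy]propan-2-yl}-5-methoxybenzoate
Conditions: t-BuMe2SiOTf (2.5 equiv), 2,6-lutidine, CH2Cl2, −78 → 0 °C
Reagents that add atoms: tert-butyldimethylsilyl triflate, CC(C)(C)[Si](C)(C)OS(=O)(=O)C(F)(F)F
Why: The silyl triflate with a hindered base silylates both the primary and the crowded benzylic hydroxyl without acid that could ionise C7''.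

**Step 18**
Reactants: 26 methyl 4-(benzyloxy)-3-{(1S,2S)-1-[4-(benzyloxy)-3-methoxyphenyl]-1,3-bis[(tert-butyldimethylsilyl)oxy]propan-2-yl}-5-methoxybenzoate
Product: 27 [4-(benzyloxy)-3-{(1S,2S)-1-[4-(benzyloxy)-3-methoxyphenyl]-1,3-bis[(tert-butyldimethylsilyl)oxy]propan-2-yl}-5-methoxyphenyl]methanol
Conditions: i-Bu2AlH (2.5 equiv), CH2Cl2, −78 °C
Reagents that add atoms: none
Why: Reduction of the aryl methyl ester to the benzylic alcohol; silyl and benzyl ethers are inert.

**Step 19**
Reactants: 27 [4-(benzyloxy)-3-{(1S,2S)-1-[4-(benzyloxy)-3-methoxyphenyl]-1,3-bis[(tert-butyldimethylsilyl)oxy]propan-2-yl}-5-methoxyphenyl]methanol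
Product: 28 1-(benzyloxy)-4-(bromomethyl)-2-{(1S,2S)-1-[4-(benzyloxy)-3-methoxyphenyl]-1,3-bis[(tert-butyldimethylsilyl)oxy]propan-2-yl}-6-methoxybenzene
Conditions: CBr4, PPh3, 2,6-lutidine (cat.), CH2Cl2, 0 °C
Reagents that add atoms: carbon tetrabromide, BrC(Br)(Br)Br
Why: Appel bromination of a primary benzylic alcohol under buffered, near-neutral conditions; the bromide is used directly.

**Step 20**
Reactants: 15 (4R)-4-{[(2S,3R)-2-[4-(benzyloxy)-3-methoxyphenyl]-3-{[(tert-butyldimethylsilyl)oxy]methyl}-7-methoxy-2,3-dihydro-1-benzofuran-5-yl]methyl}oxolan-2-one; 28 the benzylic bromide of step 19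
Product: 29 (3R,4R)-3-{[4-(benzyloxy)-3-{(1S,2S)-1-[4-(benzyloxy)-3-methoxyphenyl]-1,3-bis[(tert-butyldimethylsilyl)oxy]propan-2-yl}-5-methoxyphenyl]methyl}-4-{[(2S,3R)-2-[4-(benzyloxy)-3-methoxyphenyl]-3-{[(tert-butyldimethylsilyl)oxy]methyl}-7-methoxy-2,3-dihydro-1-benzofuran-5-yl]methyl}oxolan-2-one
Conditions: LiN(SiMe3)2, THF, −78 °C; then 28, DMPU, −78 → −40 °C
Reagents that add atoms: none
Why: Alkylation of the lithium enolate of a β-substituted γ-butyrolactone with a primary benzylic bromide. The electrophile enters anti to the C4 substituent, setting C3 as R and the 3,4-trans relation, which is also the thermodynamically preferred one.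

**Step 21**
Reactants: 29 the fully protected lactone of step 20
Product: 30 (3R,4R)-3-{[4-(benzyloxy)-3-{(1S,2S)-1-[4-(benzyloxy)-3-methoxyphenyl]-1,3-dihydroxypropan-2-yl}-5-methoxyphenyl]methyl}-4-{[(2S,3R)-2-[4-(benzyloxy)-3-methoxyphenyl]-3-(hydroxymethyl)-7-methoxy-2,3-dihydro-1-benzofuran-5-yl]methyl}oxolan-2-one
Conditions: Bu4NF, AcOH (1:1), THF, rt → 40 °C
Reagents that add atoms: none
Why: Fluoride cleaves all three silyl ethers; the acetic acid buffer keeps the medium near neutral, so the lactone is not opened and C7'' is not ionised.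

**Step 22**
Reactants: 30 the tri-O-benzyl triol of step 21
Product: 31 (3R,4R)-3-{[4-hydroxy-3-{(1S,2S)-1,3-dihydroxy-1-(4-hydroxy-3-methoxyphenyl)propan-2-yl}-5-methoxyphenyl]methyl}-4-{[(2S,3R)-3-(hydroxymethyl)-2-(4-hydroxy-3-methoxyphenyl)-7-methoxy-2,3-dihydro-1-benzofuran-5-yl]methyl}oxolan-2-one (target)
Conditions: H2 (1 atm), 10% Pd/C, EtOAc/EtOH, rt
Reagents that add atoms: none
Why: Neutral hydrogenolysis of three aryl benzyl ethers; without acid the benzylic C7''–OH and the cyclic benzylic C2–O1 bond are cleaved far more slowly than the O-benzyl groups, and the reaction is stopped at full debenzylation.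

## Compound list

1 | ferulic acid, (E)-3-(4-hydroxy-3-methoxyphenyl)prop-2-enoic acid | COc1cc(/C=C/C(=O)O)ccc1O | starting material
2 | benzyl (E)-3-[4-(benzyloxy)-3-methoxyphenyl]prop-2-enoate | COc1cc(/C=C/C(=O)OCc2ccccc2)ccc1OCc1ccccc1 | intermediate
3 | (E)-3-[4-(benzyloxy)-3-methoxyphenyl]prop-2-en-1-ol | COc1cc(/C=C/CO)ccc1OCc1ccccc1 | intermediate
4 | (E)-3-[4-(benzyloxy)-3-methoxyphenyl]prop-2-en-1-yl methyl carbonate | COc1cc(/C=C/COC(=O)OC)ccc1OCc1ccccc1 | intermediate
5 | 5-iodovanillin, 4-hydroxy-3-iodo-5-methoxybenzaldehyde | COc1cc(C=O)cc(I)c1O | starting material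
6 | 4-{[(1S)-1-[4-(benzyloxy)-3-methoxyphenyl]prop-2-en-1-yl]oxy}-3-iodo-5-methoxybenzaldehyde | C=C[C@@H](c1ccc(OCc2ccccc2)c(OC)c1)Oc1c(I)cc(C=O)cc1OC | intermediate
7 | TEMPO, (2,2,6,6-tetramethylpiperidin-1-yl)oxyl | CC1(C)CCCC(C)(C)N1[O] | starting material
8 | (2S,3R)-2-[4-(benzyloxy)-3-methoxyphenyl]-7-methoxy-3-{[(2,2,6,6-tetramethylpiperidin-1-yl)oxy]methyl}-2,3-dihydro-1-benzofuran-5-carbaldehyde | O=Cc1cc(OC)c2c(c1)[C@H](CON1C(C)(C)CCCC1(C)C)[C@@H](c1ccc(OCc3ccccc3)c(OC)c1)O2 | intermediate
9 | dimethyl succinate | COC(=O)CCC(=O)OC | starting material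
10 | (E)-3-(methoxycarbonyl)-4-[dihydrobenzofuran-5-yl group of 8]but-3-enoic acid | COC(=O)/C(CC(=O)O)=C/c1cc(OC)c2c(c1)[C@H](CON1C(C)(C)CCCC1(C)C)[C@@H](c1ccc(OCc3ccccc3)c(OC)c1)O2 | intermediate
11 | (3R)-3-(methoxycarbonyl)-4-[dihydrobenzofuran-5-yl group of 8]butanoic acid | COC(=O)[C@@H](CC(=O)O)Cc1cc(OC)c2c(c1)[C@H](CON1C(C)(C)CCCC1(C)C)[C@@H](c1ccc(OCc3ccccc3)c(OC)c1)O2 | intermediate
12 | (3R)-3-(hydroxymethyl)-4-[dihydrobenzofuran-5-yl group of 8]butanoic acid | OC[C@@H](CC(=O)O)Cc1cc(OC)c2c(c1)[C@H](CON1C(C)(C)CCCC1(C)C)[C@@H](c1ccc(OCc3ccccc3)c(OC)c1)O2 | intermediate (not isolated)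
13 | (4R)-4-{[(2S,3R)-2-[4-(benzyloxy)-3-methoxyphenyl]-7-methoxy-3-{[(2,2,6,6-tetramethylpiperidin-1-yl)oxy]methyl}-2,3-dihydro-1-benzofuran-5-yl]methyl}oxolan-2-one | O=C1C[C@@H](Cc2cc(OC)c3c(c2)[C@H](CON2C(C)(C)CCCC2(C)C)[C@@H](c2ccc(OCc4ccccc4)c(OC)c2)O3)CO1 | intermediate
14 | (4R)-4-{[(2S,3R)-2-[4-(benzyloxy)-3-methoxyphenyl]-3-(hydroxymethyl)-7-methoxy-2,3-dihydro-1-benzofuran-5-yl]methyl}oxolan-2-one | O=C1C[C@@H](Cc2cc(OC)c3c(c2)[C@H](CO)[C@@H](c2ccc(OCc4ccccc4)c(OC)c2)O3)CO1 | intermediate
15 | (4R)-4-{[(2S,3R)-2-[4-(benzyloxy)-3-methoxyphenyl]-3-{[(tert-butyldimethylsilyl)oxy]methyl}-7-methoxy-2,3-dihydro-1-benzofuran-5-yl]methyl}oxolan-2-one | O=C1C[C@@H](Cc2cc(OC)c3c(c2)[C@H](CO[Si](C)(C)C(C)(C)C)[C@@H](c2ccc(OCc4ccccc4)c(OC)c2)O3)CO1 | intermediate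
16 | methyl 3-bromo-4-hydroxy-5-methoxybenzoate (methyl 5-bromovanillate) | COC(=O)c1cc(Br)c(O)c(OC)c1 | starting material
17 | methyl 4-(benzyloxy)-3-bromo-5-methoxybenzoate | COC(=O)c1cc(Br)c(OCc2ccccc2)c(OC)c1 | intermediate
18 | methyl 4-(benzyloxy)-3-(2-tert-butoxy-2-oxoethyl)-5-methoxybenzoate | COC(=O)c1cc(CC(=O)OC(C)(C)C)c(OCc2ccccc2)c(OC)c1 | intermediate
19 | [2-(benzyloxy)-3-methoxy-5-(methoxycarbonyl)phenyl]acetic acid | COC(=O)c1cc(CC(=O)O)c(OCc2ccccc2)c(OC)c1 | intermediate
20 | [2-(benzyloxy)-3-methoxy-5-(methoxycarbonyl)phenyl]acetic pivalic anhydride | COC(=O)c1cc(CC(=O)OC(=O)C(C)(C)C)c(OCc2ccccc2)c(OC)c1 | intermediate (not isolated)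
21 | methyl 4-(benzyloxy)-3-{2-[(4S)-4-benzyl-2-oxo-1,3-oxazolidin-3-yl]-2-oxoethyl}-5-methoxybenzoate | COC(=O)c1cc(CC(=O)N2[C@@H](Cc3ccccc3)COC2=O)c(OCc2ccccc2)c(OC)c1 | intermediate
22 | 4-(benzyloxy)-3-methoxybenzaldehyde | COc1cc(C=O)ccc1OCc1ccccc1 | starting material
23 | methyl 4-(benzyloxy)-3-{(2R,3S)-1-[(4S)-4-benzyl-2-oxo-1,3-oxazolidin-3-yl]-3-[4-(benzyloxy)-3-methoxyphenyl]-1-oxo-3-[(trimethylsilyl)oxy]propan-2-yl}-5-methoxybenzoate | COc1cc([C@@H](O[Si](C)(C)C)[C@H](C(=O)N2[C@@H](Cc3ccccc3)COC2=O)c2cc(C(=O)OC)cc(OC)c2OCc2ccccc2)ccc1OCc1ccccc1 | intermediate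
24 | methyl 4-(benzyloxy)-3-{(1S,2S)-1-[4-(benzyloxy)-3-methoxyphenyl]-3-hydroxy-1-[(trimethylsilyl)oxy]propan-2-yl}-5-methoxybenzoate | COc1cc([C@@H](O[Si](C)(C)C)[C@H](CO)c2cc(C(=O)OC)cc(OC)c2OCc2ccccc2)ccc1OCc1ccccc1 | intermediate (not isolated)
25 | methyl 4-(benzyloxy)-3-{(1S,2S)-1-[4-(benzyloxy)-3-methoxyphenyl]-1,3-dihydroxypropan-2-yl}-5-methoxybenzoate | COc1cc([C@@H](O)[C@H](CO)c2cc(C(=O)OC)cc(OC)c2OCc2ccccc2)ccc1OCc1ccccc1 | intermediate
26 | methyl 4-(benzyloxy)-3-{(1S,2S)-1-[4-(benzyloxy)-3-methoxyphenyl]-1,3-bis[(tert-butyldimethylsilyl)oxy]propan-2-yl}-5-methoxybenzoate | COc1cc([C@@H](O[Si](C)(C)C(C)(C)C)[C@H](CO[Si](C)(C)C(C)(C)C)c2cc(C(=O)OC)cc(OC)c2OCc2ccccc2)ccc1OCc1ccccc1 | intermediate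
27 | [4-(benzyloxy)-3-{(1S,2S)-1-[4-(benzyloxy)-3-methoxyphenyl]-1,3-bis[(tert-butyldimethylsilyl)oxy]propan-2-yl}-5-methoxyphenyl]methanol | COc1cc([C@@H](O[Si](C)(C)C(C)(C)C)[C@H](CO[Si](C)(C)C(C)(C)C)c2cc(CO)cc(OC)c2OCc2ccccc2)ccc1OCc1ccccc1 | intermediate
28 | 1-(benzyloxy)-4-(bromomethyl)-2-{(1S,2S)-1-[4-(benzyloxy)-3-methoxyphenyl]-1,3-bis[(tert-butyldimethylsilyl)oxy]propan-2-yl}-6-methoxybenzene | COc1cc([C@@H](O[Si](C)(C)C(C)(C)C)[C@H](CO[Si](C)(C)C(C)(C)C)c2cc(CBr)cc(OC)c2OCc2ccccc2)ccc1OCc1ccccc1 | intermediate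
29 | (3R,4R)-3-{[4-(benzyloxy)-3-{(1S,2S)-1-[4-(benzyloxy)-3-methoxyphenyl]-1,3-bis[(tert-butyldimethylsilyl)oxy]propan-2-yl}-5-methoxyphenyl]methyl}-4-{[(2S,3R)-2-[4-(benzyloxy)-3-methoxyphenyl]-3-{[(tert-butyldimethylsilyl)oxy]methyl}-7-methoxy-2,3-dihydro-1-benzofuran-5-yl]methyl}oxolan-2-one | COc1cc([C@@H](O[Si](C)(C)C(C)(C)C)[C@H](CO[Si](C)(C)C(C)(C)C)c2cc(C[C@H]3C(=O)OC[C@@H]3Cc3cc(OC)c4c(c3)[C@H](CO[Si](C)(C)C(C)(C)C)[C@@H](c3ccc(OCc5ccccc5)c(OC)c3)O4)cc(OC)c2OCc2ccccc2)ccc1OCc1ccccc1 | intermediate
30 | (3R,4R)-3-{[4-(benzyloxy)-3-{(1S,2S)-1-[4-(benzyloxy)-3-methoxyphenyl]-1,3-dihydroxypropan-2-yl}-5-methoxyphenyl]methyl}-4-{[(2S,3R)-2-[4-(benzyloxy)-3-methoxyphenyl]-3-(hydroxymethyl)-7-methoxy-2,3-dihydro-1-benzofuran-5-yl]methyl}oxolan-2-one | COc1cc([C@@H](O)[C@H](CO)c2cc(C[C@H]3C(=O)OC[C@@H]3Cc3cc(OC)c4c(c3)[C@H](CO)[C@@H](c3ccc(OCc5ccccc5)c(OC)c3)O4)cc(OC)c2OCc2ccccc2)ccc1OCc1ccccc1 | intermediate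
31 | (3R,4R)-3-{[4-hydroxy-3-{(1S,2S)-1,3-dihydroxy-1-(4-hydroxy-3-methoxyphenyl)propan-2-yl}-5-methoxyphenyl]methyl}-4-{[(2S,3R)-3-(hydroxymethyl)-2-(4-hydroxy-3-methoxyphenyl)-7-methoxy-2,3-dihydro-1-benzofuran-5-yl]methyl}oxolan-2-one | COc1cc([C@@H](O)[C@H](CO)c2cc(C[C@H]3C(=O)OC[C@@H]3Cc3cc(OC)c4c(c3)[C@H](CO)[C@@H](c3ccc(O)c(OC)c3)O4)cc(OC)c2O)ccc1O | target

## Step count and risks

Total step count: 22. Longest linear sequence: 13 steps (steps 1–10, then 20–22, from ferulic acid); the western line (steps 11–19, then 20–22) has 12.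

**Step 5 (key step).**
- What may go wrong: incomplete facial selectivity of the kinetically controlled closure. The cis isomer cannot be recycled, since epimerising its C2 would lead into the enantiomeric series. The aryl radical may also be captured by the excess aminoxyl before the ring closes.
- Fallback: from 6, the aminoxyl is left out and the cyclisation is run with Bu3SnH in air-saturated toluene at ambient temperature. The cyclised primary radical is captured by dissolved dioxygen, which at millimolar concentration cannot intercept the aryl radical, and the peroxyl oxygen is reduced in the flask by the stannane. This should give (2S,3R)-2-[4-(benzyloxy)-3-methoxyphenyl]-3-(hydroxymethyl)-7-methoxy-2,3-dihydro-1-benzofuran-5-carbaldehyde F1 at a temperature where the conformational preference for trans is larger. F1 is carried on without protection: Stobbe condensation with 9 to the half-ester F2, hydrogenation as in step 7 to the (3R)-acid F3, and calcium borohydride reduction to the dihydroxy acid F4, which lactonises on acidification. The route is rejoined at 14, and the zinc step is no longer needed.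

**Step 4.**
- What may go wrong: low branched selectivity or slow substitution with the hindered, weakly nucleophilic aryloxide, and erosion of enantiomeric purity by re-ionisation of the doubly activated product ether.
- Fallback: from 22, addition of CH2=CHMgBr gives racemic 1-[4-(benzyloxy)-3-methoxyphenyl]prop-2-en-1-ol F5. Lipase-catalysed kinetic resolution (CAL-B, vinyl acetate) acetylates the R enantiomer to the acetate F7 and leaves the (S)-alcohol F6. Methyl chloroformate and pyridine convert F6 to the (S)-methyl carbonate F8. A RhCl(PPh3)3/P(OMe)3-catalysed allylic etherification with the copper aryloxide of 5 (LiN(SiMe3)2, CuI) substitutes at the carbon that carried the leaving group with overall retention. The route is rejoined at 6.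

**Step 15.**
- What may go wrong: poor anti selectivity or stalled turnover with the crowded arylacetyl imide beside the ortho benzyloxy group, and retro-aldol cleavage of unsilylated aldolate.
- Fallback: from 21, the dibutylboron enolate (Bu2BOTf, i-Pr2NEt, CH2Cl2, −78 °C) is added to 22 precomplexed with Et2AlCl. The open transition state of the boron-chelated enolate gives the same anti adduct as its free alcohol, the (2R,3S)-hydroxy imide F9. LiBH4 reduction as in step 16 rejoins the route at 25.

**Step 22.**
- What may go wrong: over-reduction, that is hydrogenolysis of benzylic C–O bonds other than the benzyl ethers. The C7''–OH is at risk once the para-phenol of ring A is free, and the C2–O1 bond of the dihydrobenzofuran is at risk throughout.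
- Fallback: from 29, the order of the last two operations is reversed. Hydrogenolysis (H2, Pd/C, EtOAc) is run while C7''–O is still a bulky silyl ether and no benzylic hydroxyl is exposed, giving the triphenol tris-silyl ether F10. Buffered fluoride (Bu4NF, AcOH) then removes the silyl groups and the route is rejoined at 31.

## Further compounds

F1 | step 5 | (2S,3R)-2-[4-(benzyloxy)-3-methoxyphenyl]-3-(hydroxymethyl)-7-methoxy-2,3-dihydro-1-benzofuran-5-carbaldehyde | O=Cc1cc(OC)c2c(c1)[C@H](CO)[C@@H](c1ccc(OCc3ccccc3)c(OC)c1)O2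
F2 | step 5 | (E)-3-(methoxycarbonyl)-4-[dihydrobenzofuran-5-yl group of F1]but-3-enoic acid | COC(=O)/C(CC(=O)O)=C/c1cc(OC)c2c(c1)[C@H](CO)[C@@H](c1ccc(OCc3ccccc3)c(OC)c1)O2
F3 | step 5 | (3R)-3-(methoxycarbonyl)-4-[dihydrobenzofuran-5-yl group of F1]butanoic acid | COC(=O)[C@@H](CC(=O)O)Cc1cc(OC)c2c(c1)[C@H](CO)[C@@H](c1ccc(OCc3ccccc3)c(OC)c1)O2
F4 | step 5 | (3R)-3-(hydroxymethyl)-4-[dihydrobenzofuran-5-yl group of F1]butanoic acid | OC[C@@H](CC(=O)O)Cc1cc(OC)c2c(c1)[C@H](CO)[C@@H](c1ccc(OCc3ccccc3)c(OC)c1)O2
F5 | step 4 | racemic 1-[4-(benzyloxy)-3-methoxyphenyl]prop-2-en-1-ol | C=CC(O)c1ccc(OCc2ccccc2)c(OC)c1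
F6 | step 4 | (1S)-1-[4-(benzyloxy)-3-methoxyphenyl]prop-2-en-1-ol | C=C[C@@H](c1ccc(OCc2ccccc2)c(OC)c1)O
F7 | step 4 | (1R)-1-[4-(benzyloxy)-3-methoxyphenyl]prop-2-en-1-yl acetate | C=C[C@H](c1ccc(OCc2ccccc2)c(OC)c1)OC(C)=O
F8 | step 4 | (1S)-1-[4-(benzyloxy)-3-methoxyphenyl]prop-2-en-1-yl methyl carbonate | C=C[C@@H](c1ccc(OCc2ccccc2)c(OC)c1)OC(=O)OC
F9 | step 15 | methyl 4-(benzyloxy)-3-{(2R,3S)-1-[(4S)-4-benzyl-2-oxo-1,3-oxazolidin-3-yl]-3-[4-(benzyloxy)-3-methoxyphenyl]-3-hydroxy-1-oxopropan-2-yl}-5-methoxybenzoate | COc1cc([C@@H](O)[C@H](C(=O)N2[C@@H](Cc3ccccc3)COC2=O)c2cc(C(=O)OC)cc(OC)c2OCc2ccccc2)ccc1OCc1ccccc1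
F10 | step 22 | tris(tert-butyldimethylsilyl) ether of 31 at the three alcohol oxygens, with free phenols | COc1cc([C@@H](O[Si](C)(C)C(C)(C)C)[C@H](CO[Si](C)(C)C(C)(C)C)c2cc(C[C@H]3C(=O)OC[C@@H]3Cc3cc(OC)c4c(c3)[C@H](CO[Si](C)(C)C(C)(C)C)[C@@H](c3ccc(O)c(OC)c3)O4)cc(OC)c2O)ccc1O
A1 | alternative 1 | (2S,3R)-5-bromo-3-{[(tert-butyldimethylsilyl)oxy]methyl}-2-(4-hydroxy-3-methoxyphenyl)-7-methoxy-2,3-dihydro-1-benzofuran | Brc1cc(OC)c2c(c1)[C@H](CO[Si](C)(C)C(C)(C)C)[C@@H](c1ccc(O)c(OC)c1)O2
A2 | alternative 1 | 4-[(2R)-2-{5-bromo-2-[(tert-butyldimethylsilyl)oxy]-3-methoxyphenyl}-3-[(tert-butyldimethylsilyl)oxy]propyl]-2-methoxyphenol | Brc1cc(OC)c(O[Si](C)(C)C(C)(C)C)c(c1)[C@H](CO[Si](C)(C)C(C)(C)C)Cc1ccc(O)c(OC)c1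
A3 | alternative 1 | 4-[(2R)-2-{5-bromo-2-[(tert-butyldimethylsilyl)oxy]-3-methoxyphenyl}-3-[(tert-butyldimethylsilyl)oxy]propylidene]-2-methoxycyclohexa-2,5-dien-1-one | Brc1cc(OC)c(O[Si](C)(C)C(C)(C)C)c(c1)[C@H](CO[Si](C)(C)C(C)(C)C)C=C1C=CC(=O)C(OC)=C1
A4 | alternative 2 | methyl (2S,3R)-5-bromo-7-methoxy-2-{3-methoxy-4-[(triisopropylsilyl)oxy]phenyl}-2,3-dihydro-1-benzofuran-3-carboxylate (2,3-cis) | Brc1cc(OC)c2c(c1)[C@@H](C(=O)OC)[C@@H](c1ccc(O[Si](C(C)C)(C(C)C)C(C)C)c(OC)c1)O2
A5 | alternative 2 | methyl 2-[5-bromo-3-methoxy-2-({3-methoxy-4-[(triisopropylsilyl)oxy]phenyl}methoxy)phenyl]-2-diazoacetate | COC(=O)C(=[N+]=[N-])c1cc(Br)cc(OC)c1OCc1ccc(O[Si](C(C)C)(C(C)C)C(C)C)c(OC)c1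
A6 | alternative 3 | (4R)-4-{[(2S,3R)-2-[4-(benzyloxy)-3-methoxyphenyl]-3-{[(tert-butyldimethylsilyl)oxy]methyl}-7-methoxy-2,3-dihydro-1-benzofuran-5-yl]methyl}oxolan-2-one (identical with 15) | O=C1C[C@@H](Cc2cc(OC)c3c(c2)[C@H](CO[Si](C)(C)C(C)(C)C)[C@@H](c2ccc(OCc4ccccc4)c(OC)c2)O3)CO1
A7 | alternative 3 | 3-{[(2S,3R)-2-[4-(benzyloxy)-3-methoxyphenyl]-3-{[(tert-butyldimethylsilyl)oxy]methyl}-7-methoxy-2,3-dihydro-1-benzofuran-5-yl]methyl}cyclobutan-1-one | O=C1CC(Cc2cc(OC)c3c(c2)[C@H](CO[Si](C)(C)C(C)(C)C)[C@@H](c2ccc(OCc4ccccc4)c(OC)c2)O3)C1
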